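**Strategy**

The ring is disconnected across its C5–C6 and C1–C2 bonds (cyclohexanol numbering: C1 carbinol, C2 side-chain methine, C3 quaternary, C4 CHBr). A catalytic enantioselective Diels–Alder reaction forms both bonds at once and sets C1 and C2. It exploits the 1,4-relationship between the oxygen at C1 and the bromine at C4, read as a 4-oxygenated cyclohexanone enol ether. The precursor is an open-chain 2-silyloxy-1,3-diene (C5=C4–C3=C2) carrying the intact (S)-linalool side chain, and 2-(benzoyloxy)acrolein, which delivers C6, C1 and its oxygen. The silyl enol ether left behind then gives the C3 quaternary centre by allylation and the C4 bromide by reduction and inversion.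

Key step: step 7

Assumption: (S)-(+)-linalool of high enantiomeric purity is taken as commercial, and the oxazaborolidine antipode used in step 7 is whichever one leaves the Si face of the α-carbon of the enal open (both antipodes are available).

Ring locants in the Why lines are those of the target (C1 carbinol, C2, C3, C4 CHBr, C5, C6).

**Route**

Step 1
Reactants: 1 (S)-(+)-linalool
Product: 2 triethyl{[(3S)-3,7-dimethylocta-1,6-dien-3-yl]oxy}silane
Conditions: Et3SiOTf, 2,6-lutidine, CH2Cl2, −78 → 0 °C
Reagents that add atoms: triethylsilyl trifluoromethanesulfonate, CC[Si](CC)(CC)OS(=O)(=O)C(F)(F)F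
Why: Silylation of a hindered tertiary alcohol with a silyl triflate and a hindered pyridine base is reliable and masks the hydroxyl against lactol formation, oxa-Michael addition and Lewis acid binding in later steps; the carbinol stereocentre is not touched.

Step 2
Reactants: 2 linalool triethylsilyl ether
Product: 4 (4S)-4-methyl-4-(triethylsilyloxy)hex-5-enal, via ozonide 3 (not isolated)
Conditions: O3, CH2Cl2, −78 °C (stopped at the end point of a Sudan Red 7B indicator); then Me2S, −78 → 25 °C
Reagents that add atoms: ozone, [O-][O+]=O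
Why: Chemoselective ozonolysis: the electron-rich trisubstituted alkene should be cleaved much faster than the monosubstituted vinyl group next to the silyloxy carbon, and reductive work-up of the ozonide gives the aldehyde whose carbonyl carbon becomes ring carbon C2.

Step 3
Reactants: 4 aldehyde; 5 3-(triphenylphosphoranylidene)butan-2-one
Product: 6 (3E,7S)-3,7-dimethyl-7-(triethylsilyloxy)nona-3,8-dien-2-one
Conditions: toluene, 100 °C
Reagents that add atoms: none
Why: Wittig olefination with a stabilised α-methyl ylide should give the E trisubstituted enone; no stereocentre is formed.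

Step 4
Reactants: 6 enone
Product: 7 tert-butyl{[(3E,7S)-3,7-dimethyl-7-(triethylsilyloxy)nona-1,3,8-trien-2-yl]oxy}dimethylsilane
Conditions: t-BuMe2SiOTf, Et3N, CH2Cl2, 0 °C
Reagents that add atoms: tert-butyldimethylsilyl trifluoromethanesulfonate, CC(C)(C)[Si](C)(C)OS(=O)(=O)C(F)(F)F
Why: Soft enolisation (silyl triflate with a tertiary amine) removes a proton from the α′ methyl group and should give the cross-conjugated 2-silyloxy-1,3-diene without disturbing the E double bond (silyl dienol ether formation).

Step 5
Reactants: 8 2,2-dimethyl-1,3-dioxan-5-one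
Product: 9 2,2-dimethyl-4H-1,3-dioxin-5-yl benzoate
Conditions: KN(SiMe3)2, THF, −78 °C; then PhCOCl, −78 → 0 °C
Reagents that add atoms: benzoyl chloride, O=C(Cl)c1ccccc1
Why: O-Acylation of the potassium enolate of the ketone with the hard acid chloride should give the enol benzoate.

Step 6
Reactants: 9 enol benzoate
Product: 10 1-formylethenyl benzoate [2-(benzoyloxy)acrolein]
Conditions: toluene, 110 °C, acetone distilled off; used at once
Reagents that add atoms: none
Why: Thermal retro-hetero-Diels–Alder reaction of the 4H-1,3-dioxine expels acetone and liberates the 2-acyloxy enal.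

Step 7
Reactants: 7 silyloxydiene; 10 2-(benzoyloxy)acrolein
Product: 11 (1S,2S)-4-[(tert-butyldimethylsilyl)oxy]-1-formyl-3-methyl-2-[(3S)-3-methyl-3-(triethylsilyloxy)pent-4-en-1-yl]cyclohex-3-en-1-yl benzoate
Conditions: the appropriate enantiomer of 3,3-diphenyl-1-(o-tolyl)tetrahydro-1H,3H-pyrrolo[1,2-c][1,3,2]oxazaborole (20 mol %), HNTf2 (18 mol %), CH2Cl2, −78 → −40 °C
Reagents that add atoms: none
Why: The cationic boron Lewis acid binds the formyl oxygen of 10 and lowers its LUMO, so that the electron-rich diene 7 adds in a concerted, asynchronous [4+2] cycloaddition of normal electron demand, the C5–C6 bond forming ahead of the C1–C2 bond; the closest known reaction type is the oxazaborolidinium-catalysed Diels–Alder reaction of 2-substituted acroleins with 2-silyloxy-1,3-dienes. The cyclohexene ring is closed by intermolecular [4+2] cycloaddition, suprafacial on both partners. C2 is set by the E geometry of the C2=C3 diene bond together with the endo orientation of the complexed formyl group, which places CHO cis and the benzoyloxy group trans to the side chain; C1, and with it the absolute sense of C2, is set by the catalyst, which leaves the Si face of the α-carbon of 10 open. The step needs regioselectivity (secured by the C4 silyloxy group, which makes C5 the nucleophilic diene terminus and sends it to the β-carbon of the enal), endo selectivity (expected for a Lewis-acid-activated enal with an open-chain diene, where the exo preference known for cyclopentadiene has no basis) and catalyst control over the faces (the remote side-chain stereocentre exerts no bias). The isolated vinyl group and both silyl ethers should be inert at this temperature.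

Step 8
Reactants: 11 cycloadduct
Product: 12 (1S,2S)-4-[(tert-butyldimethylsilyl)oxy]-1-(hydroxymethyl)-3-methyl-2-[(3S)-3-methyl-3-(triethylsilyloxy)pent-4-en-1-yl]cyclohex-3-en-1-ol
Conditions: LiAlH4, Et2O, −20 → 0 °C; Rochelle salt work-up
Reagents that add atoms: none
Why: Hydride reduction converts the aldehyde into the primary alcohol and cleaves the benzoate reductively without touching the silyl enol ether, the silyl ether or either stereocentre.

Step 9
Reactants: 12 diol
Product: 15 (1S,2S)-4-[(tert-butyldimethylsilyl)oxy]-1,3-dimethyl-2-[(3S)-3-methyl-3-(triethylsilyloxy)pent-4-en-1-yl]cyclohex-3-en-1-ol, via primary tosylate 13 (not isolated), via spiro-epoxide 14 (not isolated)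
Conditions: NaH (2.2 equiv), N-tosylimidazole, THF, 0 → 25 °C; then LiEt3BH, 0 → 25 °C
Reagents that add atoms: none
Why: Sulfonylation of the more accessible primary alkoxide is followed by intramolecular Williamson closure (3-exo-tet) to the spiro-epoxide, in which the C1–O bond is never broken, and SN2 hydride opening at the epoxide CH2 turns the hydroxymethyl group into the C1 methyl group with retention at C1.

Step 10
Reactants: 15 silyl enol ether
Product: 17 (2S,3S,4S)-4-hydroxy-2,4-dimethyl-3-[(3S)-3-methyl-3-(triethylsilyloxy)pent-4-en-1-yl]-2-(prop-2-en-1-yl)cyclohexan-1-one, via dilithium enolate 16 (not isolated)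
Conditions: MeLi (2.3 equiv), THF, 0 → 25 °C; then allyl bromide, DMPU, −78 → 0 °C
Reagents that add atoms: allyl bromide, C=CCBr
Why: Methyllithium deprotonates the hydroxyl and cleaves the enol Si–O bond to the regiodefined tetrasubstituted lithium enolate, and SN2 C-allylation forms the C3 quaternary centre with the allyl group entering axially anti to the pseudoaxial C2 side chain (allylic strain with the C3 methyl group), that is trans to the side chain and cis to the C1 oxygen.

Step 11
Reactants: 17 ketone
Product: 18 (1S,2S,3S,4R)-1,3-dimethyl-2-[(3S)-3-methyl-3-(triethylsilyloxy)pent-4-en-1-yl]-3-(prop-2-en-1-yl)cyclohexane-1,4-diol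
Conditions: LiBH(s-Bu)3 (L-Selectride), THF, −78 °C; then H2O
Reagents that add atoms: none
Why: The bulky trialkylborohydride should attack the ketone next to the quaternary carbon from the equatorial direction, as in 4,4-dimethyl-3-keto steroids, and give the axial C4 alcohol (4R) needed for inversion (diastereoselective ketone reduction).

Step 12
Reactants: 18 axial alcohol
Product: 19 (1S,2S,3S,4S)-4-bromo-1,3-dimethyl-2-[(3S)-3-methyl-3-(triethylsilyloxy)pent-4-en-1-yl]-3-(prop-2-en-1-yl)cyclohexan-1-ol
Conditions: CBr4, PPh3, toluene, 0 → 60 °C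
Reagents that add atoms: carbon tetrabromide, BrC(Br)(Br)Br
Why: Appel reaction: the secondary alcohol is activated as its alkoxyphosphonium salt and displaced by bromide with inversion (SN2), which places bromine equatorial (4S) and cis to the C3 methyl group, while the tertiary alcohol should not be activated under these conditions.

Step 13
Reactants: 19 bromide; 20 2-methylbut-3-en-2-ol
Product: 22 (1S,2S,3S,4S)-4-bromo-2-[(3S)-3-hydroxy-3-methylpent-4-en-1-yl]-3-[(2E)-4-hydroxy-4-methylpent-2-en-1-yl]-1,3-dimethylcyclohexan-1-ol, via silyl ether 21 (not isolated)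
Conditions: second-generation Grubbs catalyst (5 mol %), 20 (10 equiv), CH2Cl2, 40 °C; then Bu4NF, AcOH, THF, 25 °C
Reagents that add atoms: none
Why: Olefin cross-metathesis of the unhindered allyl group with excess tertiary allylic alcohol should give the E-1,2-disubstituted alkene (the bulky carbinol end disfavours Z), the vinyl group next to the silyloxy-bearing quaternary carbon being too hindered to take part, and buffered fluoride then cleaves the Si–O bond to release the last hydroxyl.

**Compound list**

1 | (S)-(+)-linalool [(3S)-3,7-dimethylocta-1,6-dien-3-ol] | C=C[C@@](C)(O)CCC=C(C)C | starting material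
2 | triethyl{[(3S)-3,7-dimethylocta-1,6-dien-3-yl]oxy}silane | C=C[C@@](C)(O[Si](CC)(CC)CC)CCC=C(C)C | intermediate
3 | 3,3-dimethyl-5-[(3S)-3-methyl-3-(triethylsilyloxy)pent-4-en-1-yl]-1,2,4-trioxolane (ozonide, both C5 epimers) | C=C[C@@](C)(O[Si](CC)(CC)CC)CCC1OOC(C)(C)O1 | intermediate
4 | (4S)-4-methyl-4-(triethylsilyloxy)hex-5-enal | C=C[C@@](C)(O[Si](CC)(CC)CC)CCC=O | intermediate
5 | 3-(triphenylphosphoranylidene)butan-2-one | CC(=O)C(C)=P(c1ccccc1)(c1ccccc1)c1ccccc1 | starting material
6 | (3E,7S)-3,7-dimethyl-7-(triethylsilyloxy)nona-3,8-dien-2-one | C=C[C@@](C)(O[Si](CC)(CC)CC)CC/C=C(\C)C(C)=O | intermediate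
7 | tert-butyl{[(3E,7S)-3,7-dimethyl-7-(triethylsilyloxy)nona-1,3,8-trien-2-yl]oxy}dimethylsilane | C=C[C@@](C)(O[Si](CC)(CC)CC)CC/C=C(\C)C(=C)O[Si](C)(C)C(C)(C)C | intermediate
8 | 2,2-dimethyl-1,3-dioxan-5-one | CC1(C)OCC(=O)CO1 | starting material
9 | 2,2-dimethyl-4H-1,3-dioxin-5-yl benzoate | CC1(C)OCC(OC(=O)c2ccccc2)=CO1 | intermediate
10 | 1-formylethenyl benzoate [2-(benzoyloxy)acrolein] | C=C(C=O)OC(=O)c1ccccc1 | intermediate
11 | (1S,2S)-4-[(tert-butyldimethylsilyl)oxy]-1-formyl-3-methyl-2-[(3S)-3-methyl-3-(triethylsilyloxy)pent-4-en-1-yl]cyclohex-3-en-1-yl benzoate (CHO cis to the side chain) | C=C[C@@](C)(O[Si](CC)(CC)CC)CC[C@H]1C(C)=C(O[Si](C)(C)C(C)(C)C)CC[C@]1(C=O)OC(=O)c1ccccc1 | intermediate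
12 | (1S,2S)-4-[(tert-butyldimethylsilyl)oxy]-1-(hydroxymethyl)-3-methyl-2-[(3S)-3-methyl-3-(triethylsilyloxy)pent-4-en-1-yl]cyclohex-3-en-1-ol | C=C[C@@](C)(O[Si](CC)(CC)CC)CC[C@H]1C(C)=C(O[Si](C)(C)C(C)(C)C)CC[C@]1(CO)O | intermediate
13 | [(1S,2S)-4-[(tert-butyldimethylsilyl)oxy]-1-hydroxy-3-methyl-2-[(3S)-3-methyl-3-(triethylsilyloxy)pent-4-en-1-yl]cyclohex-3-en-1-yl]methyl 4-methylbenzenesulfonate (present as its sodium alkoxide) | C=C[C@@](C)(O[Si](CC)(CC)CC)CC[C@H]1C(C)=C(O[Si](C)(C)C(C)(C)C)CC[C@]1(COS(=O)(=O)c1ccc(C)cc1)O | intermediate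
14 | tert-butyl{[(3S,4S)-5-methyl-4-[(3S)-3-methyl-3-(triethylsilyloxy)pent-4-en-1-yl]-1-oxaspiro[2.5]oct-5-en-6-yl]oxy}dimethylsilane (epoxide O trans to the side chain) | C=C[C@@](C)(O[Si](CC)(CC)CC)CC[C@H]1C(C)=C(O[Si](C)(C)C(C)(C)C)CC[C@]1(C2)O2 | intermediate
15 | (1S,2S)-4-[(tert-butyldimethylsilyl)oxy]-1,3-dimethyl-2-[(3S)-3-methyl-3-(triethylsilyloxy)pent-4-en-1-yl]cyclohex-3-en-1-ol | C=C[C@@](C)(O[Si](CC)(CC)CC)CC[C@H]1C(C)=C(O[Si](C)(C)C(C)(C)C)CC[C@]1(C)O | intermediate
16 | dilithium (3S,4S)-2,4-dimethyl-3-[(3S)-3-methyl-3-(triethylsilyloxy)pent-4-en-1-yl]-4-oxidocyclohex-1-en-1-olate | C=C[C@@](C)(O[Si](CC)(CC)CC)CC[C@H]1C(C)=C([O-])CC[C@]1(C)[O-].[Li+].[Li+] | intermediate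
17 | (2S,3S,4S)-4-hydroxy-2,4-dimethyl-3-[(3S)-3-methyl-3-(triethylsilyloxy)pent-4-en-1-yl]-2-(prop-2-en-1-yl)cyclohexan-1-one | C=C[C@@](C)(O[Si](CC)(CC)CC)CC[C@H]1[C@](C)(CC=C)C(=O)CC[C@]1(C)O | intermediate
18 | (1S,2S,3S,4R)-1,3-dimethyl-2-[(3S)-3-methyl-3-(triethylsilyloxy)pent-4-en-1-yl]-3-(prop-2-en-1-yl)cyclohexane-1,4-diol (axial secondary OH) | C=C[C@@](C)(O[Si](CC)(CC)CC)CC[C@H]1[C@](C)(CC=C)[C@H](O)CC[C@]1(C)O | intermediate
19 | (1S,2S,3S,4S)-4-bromo-1,3-dimethyl-2-[(3S)-3-methyl-3-(triethylsilyloxy)pent-4-en-1-yl]-3-(prop-2-en-1-yl)cyclohexan-1-ol | C=C[C@@](C)(O[Si](CC)(CC)CC)CC[C@H]1[C@](C)(CC=C)[C@@H](Br)CC[C@]1(C)O | intermediate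
20 | 2-methylbut-3-en-2-ol | C=CC(C)(C)O | starting material
21 | (1S,2S,3S,4S)-4-bromo-3-[(2E)-4-hydroxy-4-methylpent-2-en-1-yl]-1,3-dimethyl-2-[(3S)-3-methyl-3-(triethylsilyloxy)pent-4-en-1-yl]cyclohexan-1-ol | C=C[C@@](C)(O[Si](CC)(CC)CC)CC[C@H]1[C@](C)(C/C=C/C(C)(C)O)[C@@H](Br)CC[C@]1(C)O | intermediate
22 | (1S,2S,3S,4S)-4-bromo-2-[(3S)-3-hydroxy-3-methylpent-4-en-1-yl]-3-[(2E)-4-hydroxy-4-methylpent-2-en-1-yl]-1,3-dimethylcyclohexan-1-ol | C=C[C@@](C)(O)CC[C@H]1[C@](C)(C/C=C/C(C)(C)O)[C@@H](Br)CC[C@]1(C)O | target

**Step count and risks**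

Total step count: 13. Longest linear sequence: 11 steps (steps 1–4 and 7–13).

Steps most likely to fail:

1. Step 7. The endo preference may erode, because in the endo array the complexed formyl group lies under the C3 methyl group of the diene; the exo mode would deliver the C2 epimer, and competing binding of the ester carbonyl to boron may slow turnover. In the fallback the C1 oxygen is no longer carried in by the dienophile but is installed by an intramolecular displacement with inversion. Setting out from 7, the same cationic oxazaborolidine (antipode chosen so that C2 is again S) is used with 2-bromoacrolein F2, made from acrolein by bromination to 2,3-dibromopropanal F1 and elimination with Et3N. The exo adduct, bromo aldehyde F3, has CHO trans and Br cis to the side chain. NaBH4 in MeOH at −20 °C should give bromohydrin F4, and NaH in THF should close the epoxide by backside attack of the primary alkoxide on the tertiary C–Br bond. This is spiro-epoxide 14, where the fallback comes back to the route; LiEt3BH as in step 9 then gives 15.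

2. Step 12. Displacement at the secondary centre next to the quaternary carbon may be slow, so that elimination towards C5 (the axial leaving group has an anti-periplanar hydrogen) and dehydration of the free tertiary alcohol compete. The fallback separates activation from displacement. Setting out from 18, chloromethanesulfonyl chloride and pyridine should sulfonylate only the secondary hydroxyl to give chloromethanesulfonate F5, an isolable and highly reactive sulfonate. LiBr in DMF at moderate temperature (or Bu4NBr in toluene) should then displace it with inversion and come back to the route at 19.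

3. Step 10. Cleavage of the hindered silyl enol ether by methyllithium may be slow, proton transfer may scramble the enolate, and the facial preference of the SN2 allylation may be insufficient. The fallback is a Tsuji allylation that sets out from 15 and comes back at 17: Pd2(dba)3 (zerovalent palladium), (R)-4-tert-butyl-2-[2-(diphenylphosphanyl)phenyl]-4,5-dihydrooxazole (or its antipode, whichever is matched to the substrate bias), diallyl carbonate and Bu4N[Ph3SiF2], THF, 25 °C. The enolate is released by fluoride and allylated within the coordination sphere of palladium, which keeps the regiochemistry and adds ligand control over the C3 face; it forms no further compound (F0).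

Further compounds
F1 | step 7 | 2,3-dibromopropanal | O=CC(Br)CBr
F2 | step 7 | 2-bromoacrolein (2-bromoprop-2-enal) | C=C(Br)C=O
F3 | step 7 | (1R,2S)-1-bromo-4-[(tert-butyldimethylsilyl)oxy]-3-methyl-2-[(3S)-3-methyl-3-(triethylsilyloxy)pent-4-en-1-yl]cyclohex-3-ene-1-carbaldehyde | C=C[C@@](C)(O[Si](CC)(CC)CC)CC[C@H]1C(C)=C(O[Si](C)(C)C(C)(C)C)CC[C@]1(Br)C=O
F4 | step 7 | [(1R,2S)-1-bromo-4-[(tert-butyldimethylsilyl)oxy]-3-methyl-2-[(3S)-3-methyl-3-(triethylsilyloxy)pent-4-en-1-yl]cyclohex-3-en-1-yl]methanol | C=C[C@@](C)(O[Si](CC)(CC)CC)CC[C@H]1C(C)=C(O[Si](C)(C)C(C)(C)C)CC[C@]1(Br)CO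
F5 | step 12 | (1R,2S,3S,4S)-4-hydroxy-2,4-dimethyl-3-[(3S)-3-methyl-3-(triethylsilyloxy)pent-4-en-1-yl]-2-(prop-2-en-1-yl)cyclohexyl chloromethanesulfonate | C=C[C@@](C)(O[Si](CC)(CC)CC)CC[C@H]1[C@](C)(CC=C)[C@H](OS(=O)(=O)CCl)CC[C@]1(C)O
F0 | step 10 | none | none
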